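**Retrosynthetic overview**
1. The target consists of two identical 3,5-dihydroxy-4,4-dimethyl-6-(2-methylpropanoyl)cyclohexa-2,5-dien-1-one rings (A and B; C1 = ring C=O, C2 = bridge-bearing carbon, C3 and C5 = enol carbons, C4 = C(CH3)2, C6 = acyl-bearing carbon) joined C2–CH2–C2'.
2. Enabling feature: C1–C2–CH2–C2'–C1' is a hidden glutaryl unit lying across the bridge CH2. The remainder of each ring (C3–C4–C5–C6 plus the side-chain C=O) is a 1,3,5-tricarbonyl chain whose C4 is quaternary, so it cannot enolise and the ring cannot aromatise; every ring bond therefore joins a donor and an acceptor carbon of Claisen polarity.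
3. Key disconnection, made in both rings at once: C1–C6 (C-acylation of a β-diketone) and C2–C3 (Claisen/Dieckmann closure). This leads to pentanedioyl dichloride 6 plus two molecules of β,δ-diketo ester 5: three components, four C–C bonds, rings A and B closed one after the other in the same flask as the last step.
4. Diketo ester 5 comes from methyl isobutyrate 1 by two successive enolate C-acylations (acetyl chloride 2, then isobutyryl chloride 4).

Key step: step 3

Remark on the chemistry: the target is achiral and is drawn as one enol tautomer of a cyclic β-triketone system; the route should deliver the tautomeric mixture that this SMILES represents. Step 3 is run as a one-flask, two-stage operation and is counted as one step.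

**Step 1**
Reactants: 1 methyl 2-methylpropanoate (methyl isobutyrate); 2 acetyl chloride
Product: 3 methyl 2,2-dimethyl-3-oxobutanoate
Conditions: LDA (1.05 equiv), THF, −78 °C; enolate solution added to 2 (1.3 equiv), THF, −78→0 °C
Reagents that add atoms: none
Why: The lithium enolate of 1 (one α-hydrogen only) should be C-acylated by acetyl chloride under inverse addition (ester enolate acylation, crossed Claisen type), and the product has no proton between its carbonyl groups, so it cannot quench unreacted enolate.

**Step 2**
Reactants: 3 methyl 2,2-dimethyl-3-oxobutanoate (1.2 equiv); 4 2-methylpropanoyl chloride (isobutyryl chloride)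
Product: 5 methyl 2,2,6-trimethyl-3,5-dioxoheptanoate
Conditions: MgBr2·OEt2 (2.5 equiv), iPr2NEt (3 equiv), CH2Cl2, rt; aq. HCl work-up
Reagents that add atoms: none
Why: Soft enolisation of the magnesium-chelated keto ester 3, whose acetyl CH3 is its only enolisable position, followed by C-acylation with 4 should give the β-diketone regiospecifically (crossed Claisen-type ketone acylation); over-acylation of the hindered magnesium diketonate by the α-branched acid chloride should be slow and is further suppressed by the slight excess of 3.

**Step 3**
Reactants: 5 methyl 2,2,6-trimethyl-3,5-dioxoheptanoate (2.3 equiv); 6 pentanedioyl dichloride (glutaryl dichloride, 1.0 equiv)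
Product: 9 2,2'-methylenebis[3,5-dihydroxy-4,4-dimethyl-6-(2-methylpropanoyl)cyclohexa-2,5-dien-1-one] (the target), via bis(triacylmethane) diester 7 (not isolated), via monocyclised keto ester 8 (not isolated)
Conditions: MgCl2 (2.5 equiv), pyridine (5 equiv), THF, 0 °C, then 6 added slowly, 0 °C→rt; then KOtBu (ca. 14 equiv), THF, 0→50 °C, same flask; 2 M HCl work-up
Reagents that add atoms: none
Why: MgCl2/pyridine should convert 5 into its magnesium-chelated β-diketonate, which is C-acylated at its central carbon (future C6) by each acyl chloride end of 6 (future C1) to give 7; KOtBu should then remove a glutaryl α-CH2 proton of each triketonate, and the enolate carbon (future C2) attacks the methyl ester six atoms away (future C3), expelling methoxide, first to 8 and then to 9, each closure being made irreversible by deprotonation of the new cyclic β-triketone. The closest known reaction types are the MgCl2/amine C-acylation of 1,3-dicarbonyl compounds by acid chlorides and the Claisen (Dieckmann-type) cyclisation of polyketo esters to cyclohexane-1,3,5-triones, here telescoped and run in two directions from one five-carbon diacid unit. Rings A and B each close by a 6-(enolendo)-exo-trig attack of the enolate carbon on the ester carbonyl. No stereocentre is formed, since C4 carries two identical methyl groups and all other ring carbons are trigonal. The step needs C- over O-acylation (secured by the magnesium chelate, and any enol ester formed is itself an acyl donor towards the diketonate), a second intermolecular acylation in preference to enol-lactonisation of the pendant acyl chloride (6 is added slowly to an excess of the enolate), and enolisation at the glutaryl CH2 and not at the isobutyryl CH (a CH2 is deprotonated faster than a CH in β-dicarbonyl polyanions and leads to the less congested ring). The quaternary C4 secures that the ester can act only as an acceptor and that the ring cannot aromatise, and competing aldol additions to the anionic triketonate carbonyls are reversible whereas each Claisen closure is removed from equilibrium as the ring dianion.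

**Compound list**
1 | methyl 2-methylpropanoate (methyl isobutyrate) | COC(=O)C(C)C | starting material
2 | acetyl chloride | CC(=O)Cl | starting material
3 | methyl 2,2-dimethyl-3-oxobutanoate | COC(=O)C(C)(C)C(C)=O | intermediate
4 | 2-methylpropanoyl chloride (isobutyryl chloride) | CC(C)C(=O)Cl | starting material
5 | methyl 2,2,6-trimethyl-3,5-dioxoheptanoate | COC(=O)C(C)(C)C(=O)CC(=O)C(C)C | intermediate
6 | pentanedioyl dichloride (glutaryl dichloride) | O=C(Cl)CCCC(=O)Cl | starting material
7 | dimethyl 2,2,12,12-tetramethyl-4,10-bis(2-methylpropanoyl)-3,5,9,11-tetraoxotridecanedioate (drawn as the keto form) | COC(=O)C(C)(C)C(=O)C(C(=O)C(C)C)C(=O)CCCC(=O)C(C(=O)C(C)C)C(=O)C(C)(C)C(=O)OC | intermediate (not isolated)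
8 | methyl 7-[2,4-dihydroxy-3,3-dimethyl-5-(2-methylpropanoyl)-6-oxocyclohexa-1,4-dien-1-yl]-2,2-dimethyl-4-(2-methylpropanoyl)-3,5-dioxoheptanoate | CC(C)C(=O)C1=C(O)C(C)(C)C(O)=C(CCC(=O)C(C(=O)C(C)C)C(=O)C(C)(C)C(=O)OC)C1=O | intermediate (not isolated)
9 | 2,2'-methylenebis[3,5-dihydroxy-4,4-dimethyl-6-(2-methylpropanoyl)cyclohexa-2,5-dien-1-one] (achiral) | CC(C)C(=O)C1=C(O)C(C)(C)C(O)=C(CC2=C(O)C(C)(C)C(O)=C(C(=O)C(C)C)C2=O)C1=O | target

**Total step count:** 3
**Longest linear sequence:** 3 steps (1 → 3 → 5 → 9)

**Steps most likely to fail**

Step 3 (highest risk). The ring closure may stall because the triketonate resists a second deprotonation at the glutaryl CH2, or the acyl chloride ends of 6 may be diverted by O-acylation and enol-lactonisation before the second diketonate arrives. The fallback is the classical route through the monomeric ring and sets out from 4. Friedel–Crafts C-acylation of benzene-1,3,5-triol (phloroglucinol) with 4 (AlCl3, PhNO2/CH2Cl2, rt→45 °C) should give 2-methyl-1-(2,4,6-trihydroxyphenyl)propan-1-one F1. Geminal C-dimethylation (MeI, NaOMe, MeOH, 0 °C→rt) should dearomatise it to 3,5-dihydroxy-4,4-dimethyl-2-(2-methylpropanoyl)cyclohexa-2,5-dien-1-one F2. Condensation of two molecules of F2 with aqueous formaldehyde (cat. KOH, EtOH/water, rt; Knoevenagel–Michael sequence) should join their free ring CH positions through a CH2, and the fallback comes back to the route at 9.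

Step 2. The product diketonate may be acylated a second time to a triacylmethane, or acylation may occur on oxygen. The fallback sets out from 3 and replaces acylation by aldol addition and oxidation. The kinetic lithium enolate of 3 (LDA, THF, −78 °C) should add to 2-methylpropanal to give methyl 5-hydroxy-2,2,6-trimethyl-3-oxoheptanoate F3 (racemic). Oxidation of the secondary alcohol with Dess–Martin periodinane (CH2Cl2, rt) should give the β-diketone, and the fallback comes back to the route at 5.

Step 1. The ester enolate may add to the ketone of the product, or acetyl chloride may be dehydrochlorinated to ketene by the enolate. The fallback sets out from 1. Its lithium enolate (LDA, THF, −78 °C) should add to acetaldehyde to give methyl 3-hydroxy-2,2-dimethylbutanoate F4 (racemic). Oxidation with Dess–Martin periodinane (CH2Cl2, rt) should give the keto ester, and the fallback comes back to the route at 3.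

**Further compounds**
F1 | step 3 | 2-methyl-1-(2,4,6-trihydroxyphenyl)propan-1-one | CC(C)C(=O)c1c(O)cc(O)cc1O
F2 | step 3 | 3,5-dihydroxy-4,4-dimethyl-2-(2-methylpropanoyl)cyclohexa-2,5-dien-1-one | CC(C)C(=O)C1=C(O)C(C)(C)C(O)=CC1=O
F3 | step 2 | methyl 5-hydroxy-2,2,6-trimethyl-3-oxoheptanoate (racemic) | COC(=O)C(C)(C)C(=O)CC(O)C(C)C
F4 | step 1 | methyl 3-hydroxy-2,2-dimethylbutanoate (racemic) | COC(=O)C(C)(C)C(C)O
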